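**Plan**
- Retrosynthetic cuts, in order: the aryl–CHO bonds at C3′ and C5′, the one at C6, then the C2–C1′ bond to the pendant ring (C2 raised to the lactone level). Last, O1–C2 is cut while C2 is rebonded to the CH2 of the C4 isobutyl group.
- Enabling feature: C4 is flanked by C3 and by the isobutyl CH2, and each of these two carbons bears an isopropyl group. Tying both to C2 as a ketone carbon gives a 3-aryl-2,4-diisopropylcyclobutanone. Its mirror plane passes through C=O, the aryl-bearing ring carbon and the axis of the symmetric 2,6-dihydroxy-4-alkoxyphenyl ring A, one phenol of which is O1.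
- Forward order: ring A is bought. The four-membered ring comes from a keteniminium/styrene [2+2], and the pyranone ring from rhodium-catalysed opening of that ring. The pendant ring is joined at C2 by Friedel–Crafts arylation of the lactol acetate. The formyl groups go in last, in two regiocontrolled stages.
- Stereochemistry: the 3,4-cis relation comes from the trans aryl/isopropyl relation of the equilibrated meso ketone. The absolute configuration of C3 and C4 comes from the chiral diphosphine on rhodium. C2 is set by attack on the ring face opposite the C3 and C4 substituents.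

Key step: step 8

Assumption: the sense of enantiotopic bond selection cannot be derived for an α,α′-disubstituted cyclobutanone, so (R)-SEGPHOS is written; if a first run gives the enantiomeric lactone, the equally available (S)-ligand is used. Chroman numbering (O1, C2–C4, C4a, C5–C8, C8a; pendant ring primed) is used throughout.

Step 1
Reactants: 1 2,4,6-trihydroxybenzaldehyde
Product: 2 2,6-dihydroxy-4-isopropoxybenzaldehyde
Conditions: i-PrBr (1.1 equiv), K2CO3 (1.05 equiv), DMF, 45 °C
Reagents that add atoms: 2-bromopropane CC(C)Br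
Why: Williamson ether synthesis: the 4-OH is the most acidic hydroxyl (para to CHO) and takes no part in the hydrogen bond to the carbonyl oxygen, so one equivalent of base and halide should alkylate it first; isopropyl outlasts all later steps yet leaves with BCl3 at low temperature.

Step 2
Reactants: 2 2,6-dihydroxy-4-isopropoxybenzaldehyde
Product: 3 2,6-bis(benzyloxy)-4-isopropoxybenzaldehyde
Conditions: BnBr (2.4 equiv), K2CO3 (3 equiv), DMF, 60 °C
Reagents that add atoms: benzyl bromide BrCc1ccccc1
Why: Williamson benzylation of the two chelated phenols; benzyl ethers tolerate ylide, Tf2O/collidine and alkoxide and can be removed under neutral conditions just before the key step.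

Step 3
Reactants: 3 2,6-bis(benzyloxy)-4-isopropoxybenzaldehyde; 4 isobutyltriphenylphosphonium bromide
Product: 6 1,3-bis(benzyloxy)-5-isopropoxy-2-(3-methylbut-1-en-1-yl)benzene (E/Z mixture), via isobutylidenetriphenylphosphorane 5 (not isolated)
Conditions: NaHMDS, THF, 0 °C; then 3, −78 °C → rt
Reagents that add atoms: none
Why: Wittig olefination with a non-stabilised ylide; the E/Z composition does not matter, because the alkene geometry ends up only in the configuration of a ketone α-carbon that is equilibrated in step 6.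

Step 4
Reactants: 7 isovaleryl chloride
Product: 8 N,N,3-trimethylbutanamide
Conditions: 40% aq. Me2NH, NaOH, CH2Cl2–H2O, 0 °C
Reagents that add atoms: dimethylamine CNC
Why: Schotten–Baumann acylation of a secondary amine.

Step 5
Reactants: 6 1,3-bis(benzyloxy)-5-isopropoxy-2-(3-methylbut-1-en-1-yl)benzene; 8 N,N,3-trimethylbutanamide
Product: 11 3-[2,6-bis(benzyloxy)-4-isopropoxyphenyl]-2,4-diisopropylcyclobutanone (mixture of diastereomers), via keteniminium triflate 9 (not isolated), via cyclobutaniminium triflate 10 (not isolated)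
Conditions: Tf2O, 2,4,6-collidine (slow addition), ClCH2CH2Cl, reflux; then aq. NaHCO3, 40 °C
Reagents that add atoms: water O
Why: Keteniminium–alkene [2+2] cycloaddition followed by iminium hydrolysis: the sp carbon of 9 bonds to the alkene carbon bearing the isopropyl group, so charge builds on the benzylic carbon next to the trialkoxyaryl ring, and closure by the enamine carbon places the aryl group between the two CH(i-Pr) carbons; no stereocontrol is asked of this step.

Step 6
Reactants: 11 3-[2,6-bis(benzyloxy)-4-isopropoxyphenyl]-2,4-diisopropylcyclobutanone (mixture of diastereomers)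
Product: 12 meso-(2R,3s,4S)-3-[2,6-bis(benzyloxy)-4-isopropoxyphenyl]-2,4-diisopropylcyclobutanone (isopropyl groups cis to each other and trans to the aryl group)
Conditions: t-BuOK (0.3 equiv), t-BuOH–THF, 40 °C
Reagents that add atoms: none
Why: Base-catalysed epimerisation through the enolates: both α-carbons are exchangeable, and only the isomer with each isopropyl trans to the bulky 2,6-disubstituted aryl group (the isopropyls then 1,3-cis and pseudo-equatorial) avoids vicinal cis strain, so the mixture should drain into the meso ketone.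

Step 7
Reactants: 12 meso-(2R,3s,4S)-3-[2,6-bis(benzyloxy)-4-isopropoxyphenyl]-2,4-diisopropylcyclobutanone
Product: 13 meso-(2R,3s,4S)-3-(2,6-dihydroxy-4-isopropoxyphenyl)-2,4-diisopropylcyclobutanone
Conditions: H2 (1 atm), 10% Pd/C, EtOAc–EtOH, rt
Reagents that add atoms: none
Why: Catalytic hydrogenolysis of aryl benzyl ethers under neutral conditions leaves the cyclobutanone, its α-centres and the isopropyl ether untouched.

Step 8
Reactants: 13 meso-(2R,3s,4S)-3-(2,6-dihydroxy-4-isopropoxyphenyl)-2,4-diisopropylcyclobutanone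
Product: 14 (3R,4S)-5-hydroxy-4-isobutyl-3-isopropyl-7-isopropoxychroman-2-one
Conditions: [Rh(OH)(cod)]2 (2.5 mol %), (R)-SEGPHOS (6 mol %), toluene–t-BuOH (10:1), 40 °C
Reagents that add atoms: none
Why: Proposed new method: the Rh(I) hydroxide exchanges with one of the two equivalent ortho phenols, the aryloxide adds to the ketone from the ring face that carries the aryl group and otherwise only hydrogens (6-exo-trig closure of O1–C2 to an oxa-bridged rhodium cyclobutanolate), strain-driven β-carbon elimination breaks one acyl–Cα bond, and the secondary alkylrhodium is protonated to the isobutyl CH2 with return of a rhodium aryloxide. The closest known reaction type is the Rh/diphosphine-catalysed enantioselective opening of 3-(2-hydroxyphenyl)cyclobutanones to 3,4-dihydrocoumarins, shown only for ketones without α-substituents, where a primary alkylrhodium results; new here are cleavage towards a secondary carbon and the choice between two substituted enantiotopic bonds. C3 keeps the configuration of the α-carbon that stays on the carbonyl, and C4, pseudoasymmetric in 13, becomes stereogenic once its two ring branches differ, so one event fixes both absolute configurations: the ligand must direct cleavage to the bond between C=O and the (S)-configured α-carbon. The 3,4-cis relation is set by the substrate, because aryl and the surviving isopropyl are trans on the four-membered ring and the aryl carbon becomes a member of the lactone ring. The further selectivity needed is protonation ahead of β-hydride elimination: both aryl ortho positions bear oxygen, which excludes 1,4-rhodium migration, the second free phenol lies next to the C–Rh bond as a proton relay, and t-BuOH adds a non-nucleophilic proton pool.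

Step 9
Reactants: 14 (3R,4S)-5-hydroxy-4-isobutyl-3-isopropyl-7-isopropoxychroman-2-one
Product: 16 (3R,4S)-4-isobutyl-3-isopropyl-7-isopropoxychroman-2,5-diyl diacetate (both C2 epimers), via bis(diisobutylaluminium) hemiacetal 15 (not isolated)
Conditions: DIBAL-H (2.3 equiv), CH2Cl2, −78 °C; then pyridine, DMAP, Ac2O, −78 → 0 °C; Rochelle salt work-up
Reagents that add atoms: acetic anhydride CC(=O)OC(C)=O
Why: Low-temperature DIBAL-H reduction of the lactone with in situ acetylation of the aluminium hemiacetal (reductive acetylation of esters): the first hydride equivalent only deprotonates the phenol, the tetrahedral intermediate is trapped ring-closed, the same anhydride caps O5, and the epimerisable cis C3 centre α to the lactone carbonyl never meets a basic protection step.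

Step 10
Reactants: 16 (3R,4S)-4-isobutyl-3-isopropyl-7-isopropoxychroman-2,5-diyl diacetate; 17 1,3,5-tris(benzyloxy)benzene
Product: 18 (2R,3R,4S)-2-[2,4,6-tris(benzyloxy)phenyl]-4-isobutyl-3-isopropyl-7-isopropoxychroman-5-yl acetate
Conditions: BF3·OEt2 (1.2 equiv), 17 (3 equiv), CH2Cl2, −78 → −30 °C
Reagents that add atoms: none
Why: Lewis acid-promoted Friedel–Crafts C-arylation of a cyclic acetal acetate through its oxocarbenium ion (as in aryl C-glycoside synthesis): the C3 isopropyl and C4 isobutyl groups lie on the same ring face, so the arene should attack C2 from the other face and set (2R) with the 2,3-trans relation, which is also the more stable one, while the 5-acetate lowers the nucleophilicity of ring A and so suppresses self-arylation.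

Step 11
Reactants: 18 (2R,3R,4S)-2-[2,4,6-tris(benzyloxy)phenyl]-4-isobutyl-3-isopropyl-7-isopropoxychroman-5-yl acetate
Product: 19 (2R,3R,4S)-2-[2,4,6-tris(benzyloxy)phenyl]-4-isobutyl-3-isopropyl-7-isopropoxychroman-5-ol
Conditions: K2CO3 (cat.), MeOH–THF, 0 °C → rt
Reagents that add atoms: none
Why: Base-catalysed methanolysis of the aryl acetate frees O5 alone, since every other oxygen is an ether.

Step 12
Reactants: 19 (2R,3R,4S)-2-[2,4,6-tris(benzyloxy)phenyl]-4-isobutyl-3-isopropyl-7-isopropoxychroman-5-ol
Product: 20 (2R,3R,4S)-2-[2,4,6-tris(benzyloxy)phenyl]-5-hydroxy-4-isobutyl-3-isopropyl-7-isopropoxychroman-6-carbaldehyde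
Conditions: MgCl2, Et3N, (CH2O)n, MeCN, reflux; 1 M HCl work-up
Reagents that add atoms: paraformaldehyde (as formaldehyde) C=O
Why: Magnesium-mediated ortho-formylation of a phenol (Casnati–Skattebøl reaction): formaldehyde is delivered within the magnesium phenoxide to a carbon ortho to O5, and since the other ortho carbon is C4a and C8 has only ether neighbours, C6 is the only site that can react, while the fully etherified pendant ring is inert.

Step 13
Reactants: 20 (2R,3R,4S)-2-[2,4,6-tris(benzyloxy)phenyl]-5-hydroxy-4-isobutyl-3-isopropyl-7-isopropoxychroman-6-carbaldehyde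
Product: 21 (2R,3R,4S)-5-hydroxy-4-isobutyl-3-isopropyl-7-isopropoxy-2-(2,4,6-trihydroxyphenyl)chroman-6-carbaldehyde
Conditions: H2 (1 atm), 10% Pd/C, EtOAc, rt, stopped after three equivalents are taken up
Reagents that add atoms: none
Why: Hydrogenolysis of the three benzyl ethers; a chelated, donor-rich salicylaldehyde carbonyl and the cyclic benzylic ether of a flavan-type ring should survive short exposure at 1 atm in a non-acidic solvent.

Step 14
Reactants: 21 (2R,3R,4S)-5-hydroxy-4-isobutyl-3-isopropyl-7-isopropoxy-2-(2,4,6-trihydroxyphenyl)chroman-6-carbaldehyde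
Product: 23 5-[(2R,3R,4S)-6-formyl-5-hydroxy-4-isobutyl-3-isopropyl-7-isopropoxychroman-2-yl]-2,4,6-trihydroxyisophthalaldehyde, via bis(iminium) salt 22 (not isolated)
Conditions: POCl3 (2.4 equiv), DMF, EtOAc, 0 °C → rt; then H2O
Reagents that add atoms: N,N-dimethylformamide CN(C)C=O; water O
Why: Vilsmeier–Haack formylation, which takes free phloroglucinols to the dialdehyde stage: the pendant triphenol ring has exactly two open positions, whereas C8 sits on a ring already deactivated by the C6 formyl group and is flanked by two ether oxygens, one of them bulky; should C2–O1 ionise in the acidic medium, reclosure through O1 is favoured because O5 is tied up in the chelate with the C6 formyl group.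

Step 15
Reactants: 23 5-[(2R,3R,4S)-6-formyl-5-hydroxy-4-isobutyl-3-isopropyl-7-isopropoxychroman-2-yl]-2,4,6-trihydroxyisophthalaldehyde
Product: 24 5-[(2R,3R,4S)-6-formyl-5,7-dihydroxy-4-isobutyl-3-isopropylchroman-2-yl]-2,4,6-trihydroxyisophthalaldehyde (CNP0328914.1)
Conditions: BCl3 (1 M in CH2Cl2, excess), CH2Cl2, −78 → 0 °C; then H2O
Reagents that add atoms: none
Why: Boron trichloride cleavage of an aryl isopropyl ether, assisted by chelation to the ortho formyl group, should run at or below 0 °C, and the diformylated C2 aryl group is too electron-poor to support ionisation of C2–O1, so the three stereocentres should stay intact.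

**Compound list**
1 | 2,4,6-trihydroxybenzaldehyde | O=Cc1c(O)cc(O)cc1O | starting material
2 | 2,6-dihydroxy-4-isopropoxybenzaldehyde | O=Cc1c(O)cc(OC(C)C)cc1O | intermediate
3 | 2,6-bis(benzyloxy)-4-isopropoxybenzaldehyde | O=Cc1c(OCc2ccccc2)cc(OC(C)C)cc1OCc1ccccc1 | intermediate
4 | isobutyltriphenylphosphonium bromide | CC(C)C[P+](c1ccccc1)(c1ccccc1)c1ccccc1.[Br-] | starting material
5 | isobutylidenetriphenylphosphorane | CC(C)C=P(c1ccccc1)(c1ccccc1)c1ccccc1 | intermediate (not isolated)
6 | 1,3-bis(benzyloxy)-5-isopropoxy-2-(3-methylbut-1-en-1-yl)benzene, E/Z mixture | CC(C)C=Cc1c(OCc2ccccc2)cc(OC(C)C)cc1OCc1ccccc1 | intermediate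
7 | isovaleryl chloride | CC(C)CC(=O)Cl | starting material
8 | N,N,3-trimethylbutanamide | CC(C)CC(=O)N(C)C | intermediate
9 | N,N-dimethyl(3-methylbut-1-en-1-ylidene)ammonium triflate (keteniminium salt) | CC(C)C=C=[N+](C)C.[O-]S(=O)(=O)C(F)(F)F | intermediate (not isolated)
10 | N-{3-[2,6-bis(benzyloxy)-4-isopropoxyphenyl]-2,4-diisopropylcyclobutylidene}-N-methylmethanaminium triflate | C[N+](C)=C1C(C(C)C)C(c2c(OCc3ccccc3)cc(OC(C)C)cc2OCc2ccccc2)C1C(C)C.[O-]S(=O)(=O)C(F)(F)F | intermediate (not isolated)
11 | 3-[2,6-bis(benzyloxy)-4-isopropoxyphenyl]-2,4-diisopropylcyclobutanone, diastereomer mixture | O=C1C(C(C)C)C(c2c(OCc3ccccc3)cc(OC(C)C)cc2OCc2ccccc2)C1C(C)C | intermediate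
12 | meso-(2R,3s,4S)-3-[2,6-bis(benzyloxy)-4-isopropoxyphenyl]-2,4-diisopropylcyclobutanone | O=C1[C@H](C(C)C)[C@@H](c2c(OCc3ccccc3)cc(OC(C)C)cc2OCc2ccccc2)[C@@H]1C(C)C | intermediate
13 | meso-(2R,3s,4S)-3-(2,6-dihydroxy-4-isopropoxyphenyl)-2,4-diisopropylcyclobutanone | O=C1[C@H](C(C)C)[C@@H](c2c(O)cc(OC(C)C)cc2O)[C@@H]1C(C)C | intermediate
14 | (3R,4S)-5-hydroxy-4-isobutyl-3-isopropyl-7-isopropoxychroman-2-one | CC(C)C[C@@H]1c2c(cc(OC(C)C)cc2O)OC(=O)[C@@H]1C(C)C | intermediate
15 | O2,O5-bis(diisobutylaluminium) derivative of the (3R,4S)-chroman-2,5-diol | CC(C)C[C@@H]1c2c(cc(OC(C)C)cc2O[Al](CC(C)C)CC(C)C)OC(O[Al](CC(C)C)CC(C)C)[C@@H]1C(C)C | intermediate (not isolated)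
16 | (3R,4S)-4-isobutyl-3-isopropyl-7-isopropoxychroman-2,5-diyl diacetate, both C2 epimers | CC(C)C[C@@H]1c2c(cc(OC(C)C)cc2OC(C)=O)OC(OC(C)=O)[C@@H]1C(C)C | intermediate
17 | 1,3,5-tris(benzyloxy)benzene | c1ccc(COc2cc(OCc3ccccc3)cc(OCc3ccccc3)c2)cc1 | starting material
18 | (2R,3R,4S)-2-[2,4,6-tris(benzyloxy)phenyl]-4-isobutyl-3-isopropyl-7-isopropoxychroman-5-yl acetate | CC(C)C[C@@H]1c2c(cc(OC(C)C)cc2OC(C)=O)O[C@@H](c2c(OCc3ccccc3)cc(OCc3ccccc3)cc2OCc2ccccc2)[C@@H]1C(C)C | intermediate
19 | (2R,3R,4S)-2-[2,4,6-tris(benzyloxy)phenyl]-4-isobutyl-3-isopropyl-7-isopropoxychroman-5-ol | CC(C)C[C@@H]1c2c(cc(OC(C)C)cc2O)O[C@@H](c2c(OCc3ccccc3)cc(OCc3ccccc3)cc2OCc2ccccc2)[C@@H]1C(C)C | intermediate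
20 | (2R,3R,4S)-2-[2,4,6-tris(benzyloxy)phenyl]-5-hydroxy-4-isobutyl-3-isopropyl-7-isopropoxychroman-6-carbaldehyde | CC(C)C[C@@H]1c2c(cc(OC(C)C)c(C=O)c2O)O[C@@H](c2c(OCc3ccccc3)cc(OCc3ccccc3)cc2OCc2ccccc2)[C@@H]1C(C)C | intermediate
21 | (2R,3R,4S)-5-hydroxy-4-isobutyl-3-isopropyl-7-isopropoxy-2-(2,4,6-trihydroxyphenyl)chroman-6-carbaldehyde | CC(C)C[C@@H]1c2c(cc(OC(C)C)c(C=O)c2O)O[C@@H](c2c(O)cc(O)cc2O)[C@@H]1C(C)C | intermediate
22 | 3′,5′-bis(dimethyliminiomethyl) derivative of 21, bis(dichlorophosphate) | CC(C)C[C@@H]1c2c(cc(OC(C)C)c(C=O)c2O)O[C@@H](c2c(O)c(C=[N+](C)C)c(O)c(C=[N+](C)C)c2O)[C@@H]1C(C)C.[O-]P(=O)(Cl)Cl.[O-]P(=O)(Cl)Cl | intermediate (not isolated)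
23 | 5-[(2R,3R,4S)-6-formyl-5-hydroxy-4-isobutyl-3-isopropyl-7-isopropoxychroman-2-yl]-2,4,6-trihydroxyisophthalaldehyde | CC(C)C[C@@H]1c2c(cc(OC(C)C)c(C=O)c2O)O[C@@H](c2c(O)c(C=O)c(O)c(C=O)c2O)[C@@H]1C(C)C | intermediate
24 | 5-[(2R,3R,4S)-6-formyl-5,7-dihydroxy-4-isobutyl-3-isopropylchroman-2-yl]-2,4,6-trihydroxyisophthalaldehyde (CNP0328914.1) | CC(C)C[C@@H]1c2c(cc(O)c(C=O)c2O)O[C@@H](c2c(O)c(C=O)c(O)c(C=O)c2O)[C@@H]1C(C)C | target

**Totals**
- Total step count: 15.
- Longest linear sequence: 14 (steps 1–3 and 5–15).

**Steps most likely to fail**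

1. Step 8.
- What may go wrong: β-hydride elimination of the secondary alkylrhodium (towards the C4–H or the isopropyl C–H) may outrun protonation. The aryloxide may add only sluggishly to the flanked carbonyl. The ligand may discriminate poorly between the two enantiotopic bonds.
- Fallback (known chemistry, from 12 back to 14): the ring strain is released by a radical instead, and the racemate is resolved.
- Hydroxylamine hydrochloride/pyridine converts 12 into the cyclobutanone oxime F1, and benzoyl chloride gives the O-benzoyl oxime F2.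
- Bu3SnH/AIBN in refluxing benzene generates the iminyl radical. Its β-scission opens the ring to the secondary alkyl radical, which the stannane reduces to the racemic nitrile F3 with the relative configuration unchanged.
- Hydrogenolysis gives the bisphenol nitrile F4.
- HCl in aqueous dioxane closes the iminolactone (Pinner-type addition of the phenol) and hydrolyses it to the racemic lactone, that is 14 together with the enantiomeric lactone F5.
- Preparative HPLC on a chiral phase delivers 14.

2. Step 5.
- What may go wrong: the activated amide may attack the trialkoxyarene ring instead of the hindered, twisted double bond. The benzylic cation may also be lost before ring closure, through hydride transfer from an ortho benzyloxy methylene or through proton loss.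
- Fallback (from 6 back to 11): the ring is built with a neutral, more reactive ketene, and the second isopropyl group is added afterwards.
- Dichloroketene (Cl3CCOCl, Zn–Cu, Et2O) adds to 6 to give the dichlorocyclobutanone F6, and Zn/AcOH removes both chlorines to give the monoisopropyl cyclobutanone F7.
- Kinetic deprotonation at the CH2 with LDA and aldol addition to acetone give the tertiary alcohol F8.
- Mesylation followed by DBU elimination gives the isopropylidene ketone F9.
- Hydrogenation over Pd/C poisoned with pyridine, which spares benzyl ethers, returns 11 for the equilibration of step 6.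

3. Step 10.
- What may go wrong: proton loss from the oxocarbenium ion to the 4H-chromene, followed by reprotonation, would scramble C3. Ring A of a second molecule may act as the nucleophile. The hindered arene may attack too slowly.
- Fallback (from 14 and 17 back to 19): the polarity at C2 is reversed, and O1–C2 is closed last.
- DIBAL-H at −78 °C with aqueous work-up gives the lactol F10.
- NBS converts 17 into the aryl bromide F11, and n-BuLi at −78 °C turns it into the aryllithium F12.
- An excess of F12 adds to the open aldehyde form of F10 to give the benzylic alcohol F13.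
- Catalytic TsOH in CH2Cl2 at 0 °C ionises this highly stabilised benzylic position. Either of the two equivalent ring A phenols then closes the chroman under thermodynamic control to the 2,3-trans isomer 19.

**Further compounds**
F1 | step 8 | 3-[2,6-bis(benzyloxy)-4-isopropoxyphenyl]-2,4-diisopropylcyclobutanone oxime | ON=C1[C@H](C(C)C)[C@@H](c2c(OCc3ccccc3)cc(OC(C)C)cc2OCc2ccccc2)[C@@H]1C(C)C
F2 | step 8 | O-benzoyl oxime of 12 | O=C(ON=C1[C@H](C(C)C)[C@@H](c2c(OCc3ccccc3)cc(OC(C)C)cc2OCc2ccccc2)[C@@H]1C(C)C)c1ccccc1
F3 | step 8 | rac-(2R*,3S*)-3-[2,6-bis(benzyloxy)-4-isopropoxyphenyl]-2-isopropyl-5-methylhexanenitrile (drawn: the enantiomer leading to 14) | CC(C)C[C@H](c1c(OCc2ccccc2)cc(OC(C)C)cc1OCc1ccccc1)[C@H](C#N)C(C)C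
F4 | step 8 | rac-(2R*,3S*)-3-(2,6-dihydroxy-4-isopropoxyphenyl)-2-isopropyl-5-methylhexanenitrile (drawn: the enantiomer leading to 14) | CC(C)C[C@H](c1c(O)cc(OC(C)C)cc1O)[C@H](C#N)C(C)C
F5 | step 8 | (3S,4R)-5-hydroxy-4-isobutyl-3-isopropyl-7-isopropoxychroman-2-one (enantiomer of 14) | CC(C)C[C@H]1c2c(cc(OC(C)C)cc2O)OC(=O)[C@H]1C(C)C
F6 | step 5 | 3-[2,6-bis(benzyloxy)-4-isopropoxyphenyl]-2,2-dichloro-4-isopropylcyclobutanone | O=C1C(Cl)(Cl)C(c2c(OCc3ccccc3)cc(OC(C)C)cc2OCc2ccccc2)C1C(C)C
F7 | step 5 | 3-[2,6-bis(benzyloxy)-4-isopropoxyphenyl]-2-isopropylcyclobutanone | O=C1CC(c2c(OCc3ccccc3)cc(OC(C)C)cc2OCc2ccccc2)C1C(C)C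
F8 | step 5 | 3-[2,6-bis(benzyloxy)-4-isopropoxyphenyl]-2-(2-hydroxypropan-2-yl)-4-isopropylcyclobutanone | O=C1C(C(C)(C)O)C(c2c(OCc3ccccc3)cc(OC(C)C)cc2OCc2ccccc2)C1C(C)C
F9 | step 5 | 3-[2,6-bis(benzyloxy)-4-isopropoxyphenyl]-2-isopropyl-4-(propan-2-ylidene)cyclobutanone | O=C1C(=C(C)C)C(c2c(OCc3ccccc3)cc(OC(C)C)cc2OCc2ccccc2)C1C(C)C
F10 | step 10 | (3R,4S)-4-isobutyl-3-isopropyl-7-isopropoxychroman-2,5-diol (both C2 epimers) | CC(C)C[C@@H]1c2c(cc(OC(C)C)cc2O)OC(O)[C@@H]1C(C)C
F11 | step 10 | 2-bromo-1,3,5-tris(benzyloxy)benzene | Brc1c(OCc2ccccc2)cc(OCc2ccccc2)cc1OCc1ccccc1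
F12 | step 10 | 2,4,6-tris(benzyloxy)phenyllithium | [Li]c1c(OCc2ccccc2)cc(OCc2ccccc2)cc1OCc1ccccc1
F13 | step 10 | (2R,3S)-3-(2,6-dihydroxy-4-isopropoxyphenyl)-2-isopropyl-5-methyl-1-[2,4,6-tris(benzyloxy)phenyl]hexan-1-ol (both C1 epimers) | CC(C)C[C@H](c1c(O)cc(OC(C)C)cc1O)[C@@H](C(C)C)C(O)c1c(OCc2ccccc2)cc(OCc2ccccc2)cc1OCc1ccccc1
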